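**In the flask.** Per day, J in your flask loses a shrinking fraction, so one time constant will not serve: this is no first-order fall. You have J at 1.2 M under L at 1.44 M, and what counts is what stands at 10 d.

| flask | J | L | remark | time | volume of the second phase over the first |
|---|---|---|---|---|---|
| north-east | 0.60 M | 1.44 M | run made earlier |  |  |
| north-west | 0.90 M | 1.44 M | run made earlier |  |  |
| south | 1.2 M | 2.9 M | run made earlier |  |  |
| flask | 1.2 M | 1.44 M |  | 10 d | 1.0 |

| run | time / d | Z / % | J / % |
|---|---|---|---|
| north-east | 0.333 | 8.6 | 83.6 |
| north-east | 0.833 | 15.4 | 65.4 |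
| north-east | 1.67 | 18.2 | 49.2 |
| north-east | 2.50 | 18.1 | 41.1 |
| north-east | 4.00 | 18.4 | 31.6 |
| north-east | 5.00 | 18.3 | 28.2 |
| north-east | 6.00 | 18.4 | 25.0 |
| north-west | 0.333 | 7.9 | 83.3 |
| north-west | 0.833 | 15.8 | 64.8 |
| north-west | 1.67 | 18.1 | 50.3 |
| north-west | 2.50 | 17.3 | 42.3 |
| north-west | 4.00 | 17.7 | 33.6 |
| north-west | 5.00 | 17.4 | 29.5 |
| north-west | 6.00 | 18.4 | 26.7 |
| south | 1.25 | 29.1 | 41.9 |
| south | 2.50 | 26.3 | 28.4 |
| south | 4.00 | 23.9 | 19.9 |
| south | 5.00 | 24.1 | 15.6 |
| south | 6.00 | 24.0 | 12.8 |

(scatter of a reading: 0.5 percentage points)

- Z is meant together with its E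
- in the second phase: L, E; everything else is in the first
- charges count per volume of the first phase; a concentration in a rate is the amount of a species over the volume of its own phase; every rate counts per litre of the first phase
- the earlier runs hold the two phases in the same ratio of volumes as the flask asked about
- what has gone from J into another species counts as reacted, even if it can come back

* amount of Z and E together at 10 d, in percent of the J charged
* part of the J charged that has reacted at 10 d

**The exponent.** In the north-west run J falls from 42.3% at 2.50 d to 26.7% at 6.00 d. The logarithm of that fall over the logarithm of the growth in time gives 0.526: call it the late exponent. Your running time constant is then the time over this exponent, 11.4 d at 6.00 d.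

**When you come.** J at 6.00 d rose by 1.7 percentage points from the north-east to the north-west charge. One more such step puts your flask at 28.4%, and the exponent carries that to 21.7% at 10 d, so I expect 78.3% reacted. The same step on the flat late readings gives 17.3% of Z with E.

**Hands off.** Leave L as charged if you want this reckoning to stand: the exponent and the step were read at 1.44 M of L. The south run, with 2.9 M of it, holds less J than I expect in your flask: 12.8% at 6.00 d.

**The result.** The forecast gives 17% and 77%, holding that “most of the later J loss goes to an unseen species”. The flask gives 18.1% of Z with E and 78.0% of J reacted.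

    Z ⇌ E, rate k1*([Z] - [E]/K1) per volume of the first phase (partition coefficient = 21.0, kL = 1.50 × 10⁻⁴ /min)
    J ⇌ D (K = 0.620, k = 1.80 × 10⁻⁴ /min)
    J + X ⇌ Z (K = 0.590 /M, k = 3.50 × 10⁻⁴ /M/min)
    X ⇌ L, rate k4*([X] - [L]/K4) per volume of the first phase (partition coefficient = 0.460, kL = 0.00190 /min)
    Z → Q (k = 4.20 × 10⁻⁴ /min)

**Exponent again.** At 10.0 d the flask holds 43.7% as Q, and E makes up 14.7% of its 18.1% of Z. From the 28.8% of J this flask has at 6.00 d, the exponent gives 22.0% at 10 d, and the flask has 22.0%. From the 25.0% of J in the north-east run at 6.00 d, it gives 80.9% reacted at 10 d, and that run carried on to that time has 82.7%.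

Readings and results are calculated for substances that don't exist; the scatter is artificial.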